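**Assumption:** the target is taken as exactly the stereoisomer of the given SMILES (7S; acyl chain 2R,3R,4S; cyclohexenone 1′R,6′R, trans), and compounds 1, 4, 9 and 14 are taken as catalogue chemicals.

## Retrosynthetic overview

1. Last bond: the C7–O ester bond and the C7 centre, made by an iodide-mediated anodic acyloxylation that dearomatises ring A of a 2-benzopyran-6-one with the unprotected hydroxy acid.
2. Pyran ring (ring B, the last ring closed): orthoformate formylation and cyclodehydration of a resorcinol benzyl β-diketone; ring A is a bought arene.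
3. C3–C1′ bond: Claisen-type C-acylation of the α′-enolate of (R)-5-methylcyclohex-2-enone (ring C, from (R)-pulegone) with an arylacetyl imidazolide.
4. Hydroxy acid: (S)-Roche ester, chelation-controlled crotylation (sets C3 and C4), hydrogenation, chemoselective oxidation.
5. Ring order: ring C (bought) and ring A (bought) → ring B → dearomatisation of ring A.

## Route

**Step 1**
Reactants: 1 methyl (S)-3-hydroxy-2-methylpropanoate
Product: 2 methyl (S)-3-(benzyloxy)-2-methylpropanoate
Conditions: BnOC(=NH)CCl3 (1.3 equiv), TfOH (5 mol %), CH2Cl2/cyclohexane, 0 °C to rt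
Reagents that add atoms: benzyl 2,2,2-trichloroacetimidate, N=C(OCc1ccccc1)C(Cl)(Cl)Cl
Why: Acid-catalysed O-benzylation with the trichloroacetimidate needs no base, so the epimerisable α-centre of the Roche ester is untouched and no new stereocentre is formed.

**Step 2**
Reactants: 2 methyl (S)-3-(benzyloxy)-2-methylpropanoate
Product: 3 (S)-3-(benzyloxy)-2-methylpropanal
Conditions: i-Bu2AlH (1.05 equiv), CH2Cl2, −78 °C; aq. KNaC4H4O6
Reagents that add atoms: none
Why: Half-reduction of the ester through the cold-stable aluminium hemiacetal gives the aldehyde, which is used at once so that the α-centre does not epimerise.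

**Step 3**
Reactants: 3 (S)-3-(benzyloxy)-2-methylpropanal; 4 (E)-but-2-en-1-yl(tributyl)stannane
Product: 5 (2S,3R,4S)-1-(benzyloxy)-2,4-dimethylhex-5-en-3-ol
Conditions: MgBr2·OEt2 (2.5 equiv), CH2Cl2, −25 °C, then 4 (1.5 equiv)
Reagents that add atoms: none
Why: Chelation-controlled crotylstannane addition (Keck-type, Cram-chelate model): MgBr2 bridges the aldehyde and benzyloxy oxygens so the stannane attacks anti to the C2 methyl (2,3-anti), and the open antiperiplanar transition state gives 3,4-syn, so both new centres (3R,4S) are set by the bought C2 centre.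

**Step 4**
Reactants: 5 (2S,3R,4S)-1-(benzyloxy)-2,4-dimethylhex-5-en-3-ol
Product: 6 (2S,3R,4S)-2,4-dimethylhexane-1,3-diol
Conditions: H2 (1 atm), 10% Pd/C, EtOH, rt
Reagents that add atoms: none
Why: Heterogeneous hydrogenation turns the vinyl group into the ethyl group and hydrogenolyses the benzyl ether in one operation without touching a stereocentre.

**Step 5**
Reactants: 6 (2S,3R,4S)-2,4-dimethylhexane-1,3-diol
Product: 8 (2R,3R,4S)-3-hydroxy-2,4-dimethylhexanoic acid, via hydroxy aldehyde 7 (not isolated)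
Conditions: TEMPO (20 mol %), PhI(OAc)2 (2.2 equiv), MeCN/H2O (1:1), rt
Reagents that add atoms: water, O
Why: Oxoammonium (TEMPO) oxidation is selective for the unhindered primary alcohol and, in water, runs through the aldehyde hydrate to the acid, leaving the secondary alcohol and all three stereocentres intact.

**Step 6**
Reactants: 9 (R)-(+)-pulegone
Product: 10 (6R)-2,2,6-trimethyl-1-oxaspiro[2.5]octan-4-one (pulegone oxide; both epoxide epimers)
Conditions: 30% H2O2, LiOH·H2O (cat.), MeOH, 0 °C to rt
Reagents that add atoms: hydrogen peroxide, OO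
Why: Weitz–Scheffer nucleophilic epoxidation of the enone; the remote methyl centre is untouched and the epoxide configuration is irrelevant because that carbon is flattened later.

**Step 7**
Reactants: 10 (6R)-2,2,6-trimethyl-1-oxaspiro[2.5]octan-4-one
Product: 11 (5R)-5-methyl-2-(phenylsulfanyl)cyclohexan-1-one (C2 epimers)
Conditions: NaSPh (1.2 equiv), THF, reflux; aq. NH4Cl
Reagents that add atoms: sodium benzenethiolate, [Na+].[S-]c1ccccc1
Why: The thiolate opens the epoxide at the α-carbon and the tertiary alkoxide so formed fragments by retro-aldol loss of acetone (epoxide opening/retro-aldol cascade), leaving the α-phenylthio ketone with C5 untouched.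

**Step 8**
Reactants: 11 (5R)-5-methyl-2-(phenylsulfanyl)cyclohexan-1-one
Product: 13 (R)-5-methylcyclohex-2-en-1-one, via sulfoxide 12 (not isolated)
Conditions: mCPBA (1.0 equiv), CH2Cl2, −78 °C; then CaCO3, toluene, 80 °C
Reagents that add atoms: 3-chloroperoxybenzoic acid (oxygen kept only in intermediate 12), OOC(=O)c1cccc(Cl)c1
Why: Sulfide-to-sulfoxide oxidation followed by thermal syn-elimination of the sulfoxide can place the double bond only between C2 and C3, giving the enone with the bought C5 centre intact.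

**Step 9**
Reactants: 14 3,5-dimethoxy-4-methylbenzaldehyde
Product: 16 2-(3,5-dimethoxy-4-methylphenyl)acetonitrile, via N-alkenylformamide 15 (not isolated)
Conditions: TosMIC (1.3 equiv), t-BuOK (2.4 equiv), DME, −40 °C to rt; then MeOH, reflux
Reagents that add atoms: 4-toluenesulfonylmethyl isocyanide (TosMIC), Cc1ccc(cc1)S(=O)(=O)C[N+]#[C-]
Why: van Leusen reductive cyanation: TosMIC adds to the non-enolisable aldehyde, the oxazoline opens to the N-alkenylformamide, and methanolysis with loss of sulfinate gives the one-carbon-homologated nitrile.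

**Step 10**
Reactants: 16 2-(3,5-dimethoxy-4-methylphenyl)acetonitrile
Product: 17 2-(3,5-dihydroxy-4-methylphenyl)acetic acid
Conditions: 48% aq. HBr, AcOH, reflux
Reagents that add atoms: water, O
Why: Hot HBr hydrolyses the nitrile to the acid and cleaves both aryl methyl ethers by SN2 attack of bromide (acidic nitrile hydrolysis with ether cleavage).

**Step 11**
Reactants: 17 2-(3,5-dihydroxy-4-methylphenyl)acetic acid
Product: 19 2-[3,5-bis(tert-butyldimethylsilyloxy)-4-methylphenyl]acetic acid, via silyl ester 18 (not isolated)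
Conditions: TBSCl (3.5 equiv), imidazole (7 equiv), DMF, rt; then AcOH/THF/H2O (3:1:1), rt
Reagents that add atoms: tert-butyldimethylsilyl chloride, CC(C)(C)[Si](C)(C)Cl
Why: Persilylation followed by mild aqueous acid, which hydrolyses only the labile silyl ester, masks the acidic phenols and frees the carboxylic acid for activation (silyl ether protection).

**Step 12**
Reactants: 19 2-[3,5-bis(tert-butyldimethylsilyloxy)-4-methylphenyl]acetic acid; 13 (R)-5-methylcyclohex-2-en-1-one
Product: 22 (5R,6R)-6-{2-[3,5-bis(tert-butyldimethylsilyloxy)-4-methylphenyl]acetyl}-5-methylcyclohex-2-en-1-one, via acyl imidazolide 20 (not isolated), via lithium dienolate 21 (not isolated)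
Conditions: 19, CDI (1.1 equiv), THF, rt; separately 13 (2.2 equiv), LiN(i-Pr)2 (2.2 equiv), THF, −78 °C; add 20, −78 to −40 °C; aq. NH4Cl (excess 13 recovered)
Reagents that add atoms: 1,1′-carbonyldiimidazole (imidazolyl kept only in intermediate 20), O=C(n1ccnc1)n1ccnc1; lithium diisopropylamide (lithium kept only in intermediate 21), [Li]N(C(C)C)C(C)C
Why: Claisen-type C-acylation of the kinetic α′ (cross-conjugated) lithium enolate by the acyl imidazolide gives the β-diketone, the second equivalent of enolate being consumed by the acidic product; the new C6 centre is set trans to the bought C5 methyl by attack anti to the methyl and by equilibration of the enolisable β-diketone.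

**Step 13**
Reactants: 22 (5R,6R)-6-{2-[3,5-bis(tert-butyldimethylsilyloxy)-4-methylphenyl]acetyl}-5-methylcyclohex-2-en-1-one
Product: 25 8-hydroxy-7-methyl-3-[(1R,6R)-6-methyl-2-oxocyclohex-3-en-1-yl]-6H-isochromen-6-one, via diphenol diketone 23 (not isolated), via benzopyrylium chloride 24 (not isolated)
Conditions: HCl (3 M in EtOH), rt; then HC(OEt)3 (5 equiv), 40 °C; then aq. NaOAc
Reagents that add atoms: triethyl orthoformate, CCOC(OCC)OCC; hydrogen chloride (chloride kept only in intermediate 24), Cl
Why: Acid strips the silyl ethers, the orthoformate-derived dialkoxycarbenium ion formylates the only free, doubly activated position of the symmetric resorcinol (Gattermann-type orthoformate formylation), the C3 enol oxygen closes onto the new carbon and loss of ethanol gives the aromatic 2-benzopyrylium, which NaOAc deprotonates to the neutral quinoid; no stereocentre is formed and C1′ stays trans under thermodynamic control.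

**Step 14**
Reactants: 25 8-hydroxy-7-methyl-3-[(1R,6R)-6-methyl-2-oxocyclohex-3-en-1-yl]-6H-isochromen-6-one; 8 (2R,3R,4S)-3-hydroxy-2,4-dimethylhexanoic acid
Product: 27 Muyocopronone A, via iodo dione 26 (not isolated)
Conditions: undivided cell, graphite anode, Pt cathode, n-Bu4NI (20 mol %), 8 (1.5 equiv), 2,6-lutidine (0.5 equiv), n-Bu4NBF4 (0.1 M), MeCN, 20 °C, constant current (4 mA cm−2), 2.2 F mol−1; chromatographic separation of the C7 epimers
Reagents that add atoms: tetrabutylammonium iodide (iodine kept only in intermediate 26), CCCC[N+](CCCC)(CCCC)CCCC.[I-]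
Why: Proposed new method: iodine generated at the anode from catalytic iodide iodinates the nucleophilic central carbon C7 of the vinylogous acid 25 to the α-iodo-1,3-dione 26, whose C7 epimers interconvert by iodide-induced deiodination, and the carboxylate of 8 (made at the cathode, where protons are reduced to H2) displaces iodide at C7 in an SN2-type step organised by reversible hemiketal formation between its 3-OH and a flanking ring carbonyl (chair-like seven-membered transition state), so the C7–O bond and the C7 centre form under Curtin–Hammett substrate control by the acid's C2/C3 centres, the 7S epimer being separated from any 7R epimer; the closest known reaction types are the hypoiodite-mediated oxidative α-acyloxylation of carbonyl compounds and dearomatisation of naphthols with carboxylic acids and the Pb(OAc)4 (Wessely-type) acetoxylation of 2-benzopyrylium salts to 7-acetoxy-azaphilones, neither of which has been shown electrochemically on this ring system or with an unprotected chiral hydroxy acid.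

## Compound list

1 | methyl (S)-3-hydroxy-2-methylpropanoate ((S)-Roche ester) | COC(=O)[C@@H](C)CO | starting material
2 | methyl (S)-3-(benzyloxy)-2-methylpropanoate | COC(=O)[C@@H](C)COCc1ccccc1 | intermediate
3 | (S)-3-(benzyloxy)-2-methylpropanal | O=C[C@@H](C)COCc1ccccc1 | intermediate
4 | (E)-but-2-en-1-yl(tributyl)stannane | C/C=C/C[Sn](CCCC)(CCCC)CCCC | starting material
5 | (2S,3R,4S)-1-(benzyloxy)-2,4-dimethylhex-5-en-3-ol | C=C[C@H](C)[C@@H](O)[C@@H](C)COCc1ccccc1 | intermediate
6 | (2S,3R,4S)-2,4-dimethylhexane-1,3-diol | CC[C@H](C)[C@@H](O)[C@@H](C)CO | intermediate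
7 | (2R,3R,4S)-3-hydroxy-2,4-dimethylhexanal | CC[C@H](C)[C@@H](O)[C@@H](C)C=O | intermediate
8 | (2R,3R,4S)-3-hydroxy-2,4-dimethylhexanoic acid | CC[C@H](C)[C@@H](O)[C@@H](C)C(=O)O | intermediate
9 | (R)-(+)-pulegone, (5R)-5-methyl-2-(propan-2-ylidene)cyclohexan-1-one | C[C@@H]1CCC(=C(C)C)C(=O)C1 | starting material
10 | (6R)-2,2,6-trimethyl-1-oxaspiro[2.5]octan-4-one (both epoxide epimers) | C[C@@H]1CCC2(OC2(C)C)C(=O)C1 | intermediate
11 | (5R)-5-methyl-2-(phenylsulfanyl)cyclohexan-1-one (C2 epimers) | C[C@@H]1CCC(Sc2ccccc2)C(=O)C1 | intermediate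
12 | (5R)-5-methyl-2-(phenylsulfinyl)cyclohexan-1-one | C[C@@H]1CCC(S(=O)c2ccccc2)C(=O)C1 | intermediate
13 | (R)-5-methylcyclohex-2-en-1-one | C[C@@H]1CC=CC(=O)C1 | intermediate
14 | 3,5-dimethoxy-4-methylbenzaldehyde | COc1cc(C=O)cc(OC)c1C | starting material
15 | N-[2-(3,5-dimethoxy-4-methylphenyl)-1-(4-methylbenzenesulfonyl)ethenyl]formamide | COc1cc(C=C(NC=O)S(=O)(=O)c2ccc(C)cc2)cc(OC)c1C | intermediate
16 | 2-(3,5-dimethoxy-4-methylphenyl)acetonitrile | COc1cc(CC#N)cc(OC)c1C | intermediate
17 | 2-(3,5-dihydroxy-4-methylphenyl)acetic acid | Cc1c(O)cc(CC(=O)O)cc1O | intermediate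
18 | tert-butyldimethylsilyl 2-[3,5-bis(tert-butyldimethylsilyloxy)-4-methylphenyl]acetate | Cc1c(O[Si](C)(C)C(C)(C)C)cc(CC(=O)O[Si](C)(C)C(C)(C)C)cc1O[Si](C)(C)C(C)(C)C | intermediate
19 | 2-[3,5-bis(tert-butyldimethylsilyloxy)-4-methylphenyl]acetic acid | Cc1c(O[Si](C)(C)C(C)(C)C)cc(CC(=O)O)cc1O[Si](C)(C)C(C)(C)C | intermediate
20 | 2-[3,5-bis(tert-butyldimethylsilyloxy)-4-methylphenyl]-1-(1H-imidazol-1-yl)ethan-1-one | Cc1c(O[Si](C)(C)C(C)(C)C)cc(CC(=O)n2ccnc2)cc1O[Si](C)(C)C(C)(C)C | intermediate
21 | lithium (3R)-3-methylcyclohexa-1,5-dien-1-olate | C[C@@H]1CC=CC(O[Li])=C1 | intermediate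
22 | (5R,6R)-6-{2-[3,5-bis(tert-butyldimethylsilyloxy)-4-methylphenyl]acetyl}-5-methylcyclohex-2-en-1-one | Cc1c(O[Si](C)(C)C(C)(C)C)cc(CC(=O)[C@@H]2C(=O)C=CC[C@H]2C)cc1O[Si](C)(C)C(C)(C)C | intermediate
23 | (5R,6R)-6-[2-(3,5-dihydroxy-4-methylphenyl)acetyl]-5-methylcyclohex-2-en-1-one | Cc1c(O)cc(CC(=O)[C@@H]2C(=O)C=CC[C@H]2C)cc1O | intermediate
24 | 6,8-dihydroxy-7-methyl-3-[(1R,6R)-6-methyl-2-oxocyclohex-3-en-1-yl]isochromenylium chloride | Cc1c(O)cc2cc([C@@H]3C(=O)C=CC[C@H]3C)[o+]cc2c1O.[Cl-] | intermediate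
25 | 8-hydroxy-7-methyl-3-[(1R,6R)-6-methyl-2-oxocyclohex-3-en-1-yl]-6H-isochromen-6-one | CC1=C(O)C2=COC([C@@H]3C(=O)C=CC[C@H]3C)=CC2=CC1=O | intermediate
26 | 7-iodo-7-methyl-3-[(1R,6R)-6-methyl-2-oxocyclohex-3-en-1-yl]-6H-isochromene-6,8(7H)-dione (interconverting C7 epimers) | CC1(I)C(=O)C=C2C=C([C@@H]3C(=O)C=CC[C@H]3C)OC=C2C1=O | intermediate
27 | Muyocopronone A, (7S)-7-methyl-3-[(1R,6R)-6-methyl-2-oxocyclohex-3-en-1-yl]-6,8-dioxo-7,8-dihydro-6H-isochromen-7-yl (2R,3R,4S)-3-hydroxy-2,4-dimethylhexanoate | CC[C@H](C)[C@@H](O)[C@@H](C)C(=O)O[C@@]1(C)C(=O)C=C2C=C([C@@H]3C(=O)C=CC[C@H]3C)OC=C2C1=O | target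

## Step count and risks

Total step count: 14. Longest linear sequence: 6 steps (steps 9, 10, 11, 12, 13, 14; the other two branches are equally long).

**Step 14 (the new reaction).** This is the step most likely to fail.
- Site selectivity: iodination at C5 or C1′ could compete with C7.
- Stereoselectivity: the sense and size of the induction at C7 are not secured by precedent. A chair model with the acid substituents equatorial gives 7S when the hemiketal tether sits on C8 and 7R when it sits on C6, so the ratio must be measured.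
- Mitigation: the two C7 epimers are separable diastereomers, and an unwanted epimer can be cleaved back to 25 and 8 with Zn in AcOH and recycled.

Fallback with known chemistry, setting out from 25 and 8 and returning at 27: 25 is oxidised with 2-iodoxybenzoic acid (TFA, cat. n-Bu4NI, ClCH2CH2Cl, rt) to the tertiary alcohol (7S)-7-hydroxy-7-methyl-3-[(1R,6R)-6-methyl-2-oxocyclohex-3-en-1-yl]-6H-isochromene-6,8(7H)-dione F1, formed together with its C7 epimer. In parallel 8 is silylated (TBSOTf, 2,6-lutidine) to tert-butyldimethylsilyl (2R,3R,4S)-3-[(tert-butyldimethylsilyl)oxy]-2,4-dimethylhexanoate F2, whose silyl ester is cleaved (K2CO3, MeOH) to (2R,3R,4S)-3-[(tert-butyldimethylsilyl)oxy]-2,4-dimethylhexanoic acid F3. Yamaguchi esterification (2,4,6-Cl3C6H2COCl, Et3N, then DMAP, toluene) of F1 with F3 gives the silyl-protected ester (7S)-7-methyl-3-[(1R,6R)-6-methyl-2-oxocyclohex-3-en-1-yl]-6,8-dioxo-7,8-dihydro-6H-isochromen-7-yl (2R,3R,4S)-3-[(tert-butyldimethylsilyl)oxy]-2,4-dimethylhexanoate F4. HF·pyridine then gives 27, which is separated from its C7 epimer by HPLC.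

**Step 12 (C-acylation of the enolate).** Risks are O-acylation, ketene formation from the arylacetyl donor and proton transfer. Fallback by aldol addition and oxidation, setting out from 19 and 13 and returning at 22: 19 is reduced (BH3·SMe2, THF) to 2-[3,5-bis(tert-butyldimethylsilyloxy)-4-methylphenyl]ethan-1-ol F5 and oxidised (Dess–Martin periodinane) to 2-[3,5-bis(tert-butyldimethylsilyloxy)-4-methylphenyl]acetaldehyde F6. Addition of the lithium dienolate 21 at −78 °C gives the β-hydroxy ketone (5R,6R)-6-{2-[3,5-bis(tert-butyldimethylsilyloxy)-4-methylphenyl]-1-hydroxyethyl}-5-methylcyclohex-2-en-1-one F7, and a second Dess–Martin oxidation gives 22.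

**Step 13 (formylative pyrylium formation).** Risks are oligomerisation of the free resorcinol and side reactions of the enone and β-diketone in acid. Fallback that brings in C1 at the lower oxidation level, setting out from 22 and returning at 25: 22 is desilylated (HCl, MeOH) to 23 and closed with paraformaldehyde (1 equiv, p-TsOH, oxa-Pictet–Spengler-type) to 7-methyl-3-[(1R,6R)-6-methyl-2-oxocyclohex-3-en-1-yl]-1H-isochromene-6,8-diol F8. Hydride abstraction with DDQ gives the benzopyrylium, and aq. NaOAc gives 25.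

## Further compounds

F1 | step 14 | (7S)-7-hydroxy-7-methyl-3-[(1R,6R)-6-methyl-2-oxocyclohex-3-en-1-yl]-6H-isochromene-6,8(7H)-dione | C[C@]1(O)C(=O)C=C2C=C([C@@H]3C(=O)C=CC[C@H]3C)OC=C2C1=O
F2 | step 14 | tert-butyldimethylsilyl (2R,3R,4S)-3-[(tert-butyldimethylsilyl)oxy]-2,4-dimethylhexanoate | CC[C@H](C)[C@@H](O[Si](C)(C)C(C)(C)C)[C@@H](C)C(=O)O[Si](C)(C)C(C)(C)C
F3 | step 14 | (2R,3R,4S)-3-[(tert-butyldimethylsilyl)oxy]-2,4-dimethylhexanoic acid | CC[C@H](C)[C@@H](O[Si](C)(C)C(C)(C)C)[C@@H](C)C(=O)O
F4 | step 14 | (7S)-7-methyl-3-[(1R,6R)-6-methyl-2-oxocyclohex-3-en-1-yl]-6,8-dioxo-7,8-dihydro-6H-isochromen-7-yl (2R,3R,4S)-3-[(tert-butyldimethylsilyl)oxy]-2,4-dimethylhexanoate | CC[C@H](C)[C@@H](O[Si](C)(C)C(C)(C)C)[C@@H](C)C(=O)O[C@@]1(C)C(=O)C=C2C=C([C@@H]3C(=O)C=CC[C@H]3C)OC=C2C1=O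
F5 | step 12 | 2-[3,5-bis(tert-butyldimethylsilyloxy)-4-methylphenyl]ethan-1-ol | Cc1c(O[Si](C)(C)C(C)(C)C)cc(CCO)cc1O[Si](C)(C)C(C)(C)C
F6 | step 12 | 2-[3,5-bis(tert-butyldimethylsilyloxy)-4-methylphenyl]acetaldehyde | Cc1c(O[Si](C)(C)C(C)(C)C)cc(CC=O)cc1O[Si](C)(C)C(C)(C)C
F7 | step 12 | (5R,6R)-6-{2-[3,5-bis(tert-butyldimethylsilyloxy)-4-methylphenyl]-1-hydroxyethyl}-5-methylcyclohex-2-en-1-one (carbinol epimers) | Cc1c(O[Si](C)(C)C(C)(C)C)cc(CC(O)[C@@H]2C(=O)C=CC[C@H]2C)cc1O[Si](C)(C)C(C)(C)C
F8 | step 13 | 7-methyl-3-[(1R,6R)-6-methyl-2-oxocyclohex-3-en-1-yl]-1H-isochromene-6,8-diol | Cc1c(O)cc2C=C([C@@H]3C(=O)C=CC[C@H]3C)OCc2c1O
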